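Take two flasks, maple and birch, that differ in temperature alone, and ask where each stands at the end. Starting material is opened by free catalyst to open intermediate. Open intermediate binds free catalyst reversibly as catalyst intermediate, and this meets reagent, again reversibly, to give product and free catalyst back.

| flask | starting material | reagent | free catalyst | temperature | remark | time |
|---|---|---|---|---|---|---|
| blue | 20 mM | 14 mM | 0.40 mM | 75 °C | run made earlier |  |
| red | 20 mM | 14 mM | 0.90 mM | 88 °C | run made earlier |  |
| violet | 30 mM | 14 mM | 0.60 mM | 75 °C | run made earlier |  |
| maple | 20 mM | 14.0 mM | 0.60 mM | 80 °C |  | 3.0 h |
| birch | 20 mM | 14.0 mM | 0.60 mM | 95 °C |  | 3.0 h |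

- blue (time / h: product / %, starting material / %): 0.250: 16, 75; 0.333: 23, 69; 0.500: 36, 57; 0.833: 47, 39; 1.33: 59, 23; 2.00: 64, 15; 3.00: 67, 5
- red (time / h: product / %, starting material / %): 0.250: 57, 30; 0.333: 62, 20; 0.500: 66, 12; 0.833: 65, 0; 1.33: 67, 0; 2.00: 70, 0; 3.00: 66, 0
- violet (time / h: product / %, starting material / %): 0.667: 42, 38; 1.33: 43, 14; 2.00: 45, 6; 2.50: 44, 4; 3.00: 46, 2

(standard deviation of a reading: 2 percentage points)

- the analysis behind the earlier runs scatters by 2 percentage points, standard deviation
- steps under discussion: starting material + free catalyst -> free catalyst + open intermediate; free catalyst + open intermediate <-> catalyst intermediate; reagent + catalyst intermediate <-> free catalyst + product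

- the flask that comes out highest in amount of product, in percent of the starting material charged, or "all alike" when all lie within 1.5 percentage points (maple / birch / all alike)
- product at the end, in percent of the starting material charged, maple
- product at the end, in percent of the starting material charged, birch

The first chemist argues from a ceiling: each product takes one reagent, so with these charges product stops at reagent over starting material, 70.0% in both flasks, just as violet's last reading of 46% sits by its ceiling of 46.7%. Time is no obstacle, she says, since both flasks are hotter and richer in catalyst than blue, which already reads 67% with 5% of its starting material left.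

The second chemist points to red, whose last four readings, taken with no starting material showing, average 67.0%, which is 3 percentage points below the ceiling on readings that scatter by 2 points. Adding the last two steps cancels the free catalyst and leaves open intermediate plus reagent giving product, so she carries the closing ratio, product divided by reagent left times open intermediate left at standstill, which is the equilibrium constant of that sum.

In red, counting whatever isn't product as open intermediate, I reckon 13.4 mM of product, 0.600 mM of reagent and 6.60 mM of open intermediate, so the ratio reads 3.38 mM⁻¹. This is a rough reading, since the reagent left is a small difference of larger numbers. I then go round for maple, assuming the ratio carries over from red's temperature. The ceiling as first answer leaves 0.690 mM of reagent, and putting that back leaves 0.588 mM, so product comes to 67.1%, the same for birch, whose charges are equal.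

The forecast stands on the second chemist's side, holding that red “hints at a reversible last step”, but it differs from my figure: 67.5% for maple, 66.5% for birch, and so all alike.

The flasks give 66.9% in maple and 67.2% in birch, so the answer is all alike.

    starting material + free catalyst → free catalyst + open intermediate (k = 66.0 M⁻¹ min⁻¹, Ea = 50.0 kJ mol⁻¹)
    free catalyst + open intermediate ⇌ catalyst intermediate (K = 67.0 M⁻¹, k = 1600 M⁻¹ min⁻¹, Ea = 56.0 kJ mol⁻¹, ΔH = 3.00 kJ mol⁻¹)
    reagent + catalyst intermediate ⇌ free catalyst + product (K = 50.0, k = 1000 M⁻¹ min⁻¹, Ea = 53.0 kJ mol⁻¹, ΔH = 4.00 kJ mol⁻¹)
    (constants at 80 °C)

Put back with birch's product, the ratio says 4.32% of the reagent charge is left, and birch holds 4.07%. The main reason birch stops at 67.2% is the shrinking supply of reagent: with reagent kept from shrinking, birch gives 98.0%, whereas taking away the backward run of the last step, which is only a part of the story, gives 70.0%. The ceiling view comes into its own in a neighbour of birch charged with 34 mM of starting material, where the ceiling is 41.2% and one round of the ratio leaves 0.207 mM of reagent, so product is 40.6%; that neighbour gives 40.6%.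

The runs were computed with constants of no real substance.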